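Start from a small charge: red holds 0.012 M of substrate at 5 °C, and you want to know how clean it stays beside the other flasks.

| flask | substrate | partner | temperature | remark | time |
|---|---|---|---|---|---|
| theta | 0.015 M | 0.045 M | −1 °C | run made earlier |  |
| beta | 0.045 M | 0.045 M | 29 °C | run made earlier |  |
| gamma | 0.13 M | 0.045 M | −1 °C | run made earlier |  |
| zeta | 0.050 M | 0.053 M | 29 °C | run made earlier |  |
| violet | 0.050 M | 0.100 M | 40 °C |  | 30 d |
| amber | 0.080 M | 0.100 M | 25 °C |  | 30 d |
| green | 0.15 M | 0.200 M | −15 °C |  | 30 d |
| ochre | 0.050 M | 0.0450 M | 25 °C |  | 30 d |
| blue | 0.050 M | 0.0250 M | 10 °C |  | 30 d |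
| red | 0.012 M | 0.200 M | 5 °C |  | 30 d |

- theta (time / d: target / %, side product / %): 20.0: 4.5, 0; 40.0: 16.1, 0.2; 80.0: 39.6, 1.1; 100: 48.2, 0
- beta (time / d: target / %, side product / %): 2.50: 36.2, 1.7; 8.00: 41.4, 5.5; 15.0: 42.5, 9.1; 20.0: 40.6, 13.6; 30.0: 37.9, 16.5
- gamma (time / d: target / %, side product / %): 10.0: 1.1, 0; 20.0: 5.7, 2.1; 30.0: 6.4, 1.6; 50.0: 13.6, 3.8; 100: 23.5, 6.4
- zeta (time / d: target / %, side product / %): 6.00: 39.6, 5.9; 12.0: 40.8, 10.4; 20.0: 39.1, 14.2; 25.0: 37.5, 15.8; 30.0: 38.1, 20.1

(standard deviation of a reading: 1 percentage point)

- a species is counted by the substrate in it: one side product counts as two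
- what was read earlier has a scatter of 1 percentage point, one standard deviation

- the flasks by share of target in all that became target or side product, highest first, at 30 d (violet / amber / green / ochre / blue / red)
- the same order at 40 h (violet / amber / green / ochre / blue / red)
- the share of target in all that became target or side product of the flask you put first, at 30 d
- the share of target in all that became target or side product of the flask you put last, at 30 d

Turn the question round for violet: what must be true for it to hold more target than side product at 30 d? Zeta shows the pattern. Its target peaks at a reading of 40.8%, while its side product climbs nearly straight to 20.1% at 30.0 d. So call the crossing time t× the target plateau divided by the daily gain of side product 60.9 d; that value is zeta's. While target stays flat, target over side product, your running selectivity factor, is t×/t, and the share is t×/(t×+t). The opposite outcome therefore needs t× beyond 30 d.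

To scale t×, I assume side product grows in step with c(substrate). At 100 d gamma reads more side product than theta, at the same temperature and partner, 6.4% against 0%. Per unit of c(substrate), beta's mean gain is 24.8 times gamma's, between −1 °C and 29 °C.

I hold the plateau at zeta's, whatever the partner, and spread that factor as a constant ratio per degree. Violet has zeta's substrate charge, so this reckoning gives it a t× of 18.8 d. That is shorter than 30 d, so I reckon a share of 38.5%. The opposite outcome would need t× longer by a factor of 1.60. Red gets 3310 d, a share of 99.1%. Blue gets 466 d, ochre 93.4 d and amber 58.4 d. Gamma's target is still climbing at its last readings, from 13.6% to 23.5%, so gamma gives me no plateau for green. I take gamma's share at 30.0 d instead, a reading of 80.0% with its scatter, though gamma stood at −1 °C and green stands at −15 °C. My order is red, blue, green, ochre, amber, violet. The rule needs a plateau, so I leave the order at 40 h unreckoned.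

The forecast gave red > amber > blue > green > ochre > violet at 30 d and red > violet > amber > ochre > blue > green at 40 h, with 99.8% first and 51% last (42% to 62%), calling green “lag-dominated, uncertain”.

The simulation gives red > blue > ochre > amber > green > violet at 30 d and red > ochre > amber > blue > violet > green at 40 h, with 99.4% for red, 36.5% for violet and 68.8% for green at 30 d.

    substrate + partner ⇌ intermediate (K = 42.0 M⁻¹, k = 0.00661 M⁻¹ min⁻¹, Ea = 84.0 kJ mol⁻¹, ΔH = 4.00 kJ mol⁻¹)
    intermediate ⇌ target + by-product (K = 0.0573 M, k = 7.14 × 10⁻⁴ min⁻¹, Ea = 96.0 kJ mol⁻¹, ΔH = −88.0 kJ mol⁻¹)
    substrate + intermediate → side product (k = 4.46 × 10⁻⁴ M⁻¹ min⁻¹, Ea = 79.0 kJ mol⁻¹)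
    (constants at 25 °C)

Violet's target and side product stand level at 15.0 d, 26.7% against 27.3%, where t× said 18.8 d, but target stands below the plateau I held. At 0.106 d violet makes intermediate 1.71 times as fast as it uses it up, each step taken net, and at 30.0 d that figure is 0.308, with 26.5% still held as intermediate. Now take a flask like violet kept at 55 °C: t× becomes 3.76 d, a share of 11.1%, though the straight line of side product reaches the whole charge at 9.22 d, so this is rough. The simulation gives 8.58%, with target 7.27% and side product 77.5%.

The readings were generated by integration for substances that don't exist, and the scatter is random.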